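In chromanone numbering, ring B is disconnected at its two bonds to ring A, O1–C8a and C4–C4a. What remains of the pyranone is the cis-β-lactone (3S,4R)-3,4-dimethyloxetan-2-one, which already holds C2 and C3; ring A is an aryl fluoride whose C8a–F sits next to a lithiated C4a. In one flask the aryllithium opens the lactone at its acyl carbon and the released alkoxide displaces fluoride, so the arene edge C4a–C8a is inserted into the lactone's acyl–oxygen bond (four- to six-membered ring expansion). The step exploits the ortho ether/ketone pattern O1–C8a=C4a–C4=O. Lavandulyl is installed before, the C6 arylpropanoic arm and the dearomatising C8 prenylation after.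

Key step: step 8

Remark: (R)-lavandulol (the natural enantiomer) is taken as a purchasable starting material; "(S)-lavandulyl" below means the (2S)-5-methyl-2-(prop-1-en-2-yl)hex-4-en-1-yl group, which has the same spatial arrangement as (R)-lavandulol.

Step 1
Reactants: 1 (S)-4-benzyl-3-propionyloxazolidin-2-one; 2 acetaldehyde
Product: 4 (4S)-4-benzyl-3-[(2S,3R)-3-hydroxy-2-methylbutanoyl]oxazolidin-2-one, via Z-boron enolate 3 (not isolated)
Conditions: Bu2BOTf, i-Pr2NEt, CH2Cl2, 0 °C; 2, −78 → 0 °C; then pH 7 buffer, MeOH, H2O2, 0 °C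
Reagents that add atoms: none
Why: Evans syn-aldol reaction: the Z-boron enolate reacts through a closed Zimmerman–Traxler chair on the face opposite the benzyl group, which sets the (2S,3R) pair that becomes C3 and C2 of ring B.

Step 2
Reactants: 4 (4S)-4-benzyl-3-[(2S,3R)-3-hydroxy-2-methylbutanoyl]oxazolidin-2-one
Product: 6 (2S,3R)-3-hydroxy-2-methylbutanoic acid, via lithium peroxycarboxylate 5 (not isolated)
Conditions: LiOH, H2O2, THF/H2O, 0 °C; Na2SO3 (aq); HCl to pH 2
Reagents that add atoms: hydrogen peroxide, OO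
Why: Hydroperoxide-mediated cleavage of the Evans auxiliary attacks the exocyclic imide carbonyl selectively, and the peracid formed first is reduced by sulfite, so the acid should be obtained without touching either stereocentre.

Step 3
Reactants: 6 (2S,3R)-3-hydroxy-2-methylbutanoic acid
Product: 8 (3S,4R)-3,4-dimethyloxetan-2-one, via mixed sulfonic anhydride 7 (not isolated)
Conditions: PhSO2Cl, pyridine, 0 → 5 °C
Reagents that add atoms: none
Why: β-Lactonisation by carboxyl activation (sulfonyl chloride/pyridine method): the hydroxyl oxygen closes onto the mixed anhydride (4-exo-trig) with no bond to either stereocentre broken, so the syn acid should give the cis lactone.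

Step 4
Reactants: 9 (R)-lavandulol
Product: 10 (3R)-3-(iodomethyl)-2,6-dimethylhepta-1,5-diene
Conditions: I2, PPh3, imidazole, CH2Cl2, 0 °C
Reagents that add atoms: iodine, II
Why: Appel iodination is an SN2 displacement at the primary carbon and leaves the adjacent stereocentre and both alkenes untouched.

Step 5
Reactants: 11 5-fluororesorcinol
Product: 12 1-fluoro-3,5-bis(methoxymethoxy)benzene
Conditions: MOMCl, i-Pr2NEt, CH2Cl2, 0 → 23 °C
Reagents that add atoms: chloromethyl methyl ether, COCCl
Why: Base-mediated O-alkylation of both phenols (Williamson type) gives the bis-MOM ether whose acetal oxygens direct the later lithiations.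

Step 6
Reactants: 12 1-fluoro-3,5-bis(methoxymethoxy)benzene
Product: 16 [4-fluoro-3-iodo-2,6-bis(methoxymethoxy)phenyl]trimethylsilane, via aryllithium 13 (not isolated), via arylsilane 14 (not isolated), via aryllithium 15 (not isolated)
Conditions: n-BuLi, THF, 0 °C; Me3SiCl, −78 → 23 °C; n-BuLi, −78 °C; I2, −78 °C
Reagents that add atoms: chlorotrimethylsilane, C[Si](C)(C)Cl; iodine, II
Why: Two directed ortho-metalations in one flask: butyllithium should first remove the proton flanked by both MOM ethers (coordination control) and the silyl group blocks that site, so the second lithiation can only occur at one of the two equivalent positions between fluorine and OMOM, where iodine traps it.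

Step 7
Reactants: 10 (3R)-3-(iodomethyl)-2,6-dimethylhepta-1,5-diene; 16 [4-fluoro-3-iodo-2,6-bis(methoxymethoxy)phenyl]trimethylsilane
Product: 18 {4-fluoro-2,6-bis(methoxymethoxy)-3-[(S)-lavandulyl]phenyl}trimethylsilane, via alkylzinc iodide 17 (not isolated)
Conditions: 10, Zn dust, LiCl, THF, 40 °C; then 16, Pd(OAc)2 (3 mol %), SPhos (6 mol %), THF, 50 °C
Reagents that add atoms: none
Why: Negishi sp3–sp2 cross-coupling: zinc inserts into the primary C–I bond and the Pd/SPhos catalyst couples the alkylzinc with the hindered aryl iodide under conditions that tolerate the alkenes, the aryl fluoride and the silane, the stereocentre being one carbon away from the C–Zn bond and therefore unaffected.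

Step 8
Reactants: 18 {4-fluoro-2,6-bis(methoxymethoxy)-3-[(S)-lavandulyl]phenyl}trimethylsilane; 8 (3S,4R)-3,4-dimethyloxetan-2-one
Product: 21 (2R,3S)-5,7-bis(methoxymethoxy)-2,3-dimethyl-8-[(S)-lavandulyl]-6-(trimethylsilyl)-2,3-dihydro-4H-chromen-4-one, via aryllithium 19 (not isolated), via lithium aldolate 20 (not isolated)
Conditions: n-BuLi, THF, −78 °C; 8, −78 °C; then DMPU, −78 → 23 °C
Reagents that add atoms: none
Why: Lithiation can only take place at the one remaining arene C–H, which is acidified by the flanking fluorine and MOM ether, and at −78 °C this aryllithium attacks the strained lactone at its acyl carbon (acyl–oxygen cleavage, the usual course with hard organolithiums), which forms C4–C4a and releases the C2 oxygen as lithium aldolate 20. On warming, that alkoxide adds to C8a, now activated by the ortho ketone, and fluoride leaves (intramolecular SNAr through a Meisenheimer intermediate), which forms O1–C8a and closes ring B in the 6-endo-trig addition–elimination mode. The closest known reaction types are ketone formation from aryllithiums and lactones and the SNAr cyclisation of β-hydroxy 2-fluoroaryl ketones to chroman-4-ones; the net result, insertion of an arene C=C edge into an acyl–oxygen bond, parallels aryne σ-insertion. No stereocentre is created: C2 keeps its configuration because its C–O bond is never broken and C3 is carried over from the lactone, so the cis-2,3 relationship is the one set by the Evans aldol. The step needs acyl rather than alkyl attack on the lactone (secured by the hard nucleophile and the secondary O-bearing carbon), fluoride rather than the other ortho substituent OMOM as leaving group (secured by the far higher SNAr nucleofugality of fluoride), and ring closure faster than retro-aldol cleavage or α-epimerisation of 20 (favoured by the lithium counter-ion, the low temperature and the late addition of DMPU).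

Step 9
Reactants: 21 (2R,3S)-5,7-bis(methoxymethoxy)-2,3-dimethyl-8-[(S)-lavandulyl]-6-(trimethylsilyl)-2,3-dihydro-4H-chromen-4-one
Product: 22 (2R,3S)-5,7-dihydroxy-2,3-dimethyl-8-[(S)-lavandulyl]-2,3-dihydro-4H-chromen-4-one
Conditions: 3 M HCl, MeOH, 23 → 40 °C
Reagents that add atoms: none
Why: Acidic methanolysis cleaves both MOM acetals and, once the flanking hydroxyls are free, ipso-protonation should remove the silyl blocking group (protodesilylation), exposing C6–H for the next step.

Step 10
Reactants: 22 (2R,3S)-5,7-dihydroxy-2,3-dimethyl-8-[(S)-lavandulyl]-2,3-dihydro-4H-chromen-4-one; 23 (E)-cinnamaldehyde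
Product: 24 (4S,7S,8R)-2,5-dihydroxy-7,8-dimethyl-10-[(S)-lavandulyl]-4-phenyl-3,4,7,8-tetrahydro-2H,6H-pyrano[3,2-g]chromen-6-one (lactol on O7; anomeric mixture)
Conditions: (S)-α,α-diphenylprolinol trimethylsilyl ether (20 mol %), PhCO2H (20 mol %), toluene, 0 → 23 °C
Reagents that add atoms: none
Why: Iminium-ion Friedel–Crafts alkylation under diarylprolinol silyl ether catalysis followed by hemiacetalisation: the only free ring carbon (C6) adds to C-β of the E-iminium ion on the face left open by the diphenyl(silyloxy)methyl group of the (S)-catalyst (the Si face), which should give the (S) benzylic centre.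

Step 11
Reactants: 24 lactol from step 10
Product: 25 (4S,7S,8R)-5-hydroxy-7,8-dimethyl-10-[(S)-lavandulyl]-4-phenyl-3,4,7,8-tetrahydro-2H,6H-pyrano[3,2-g]chromene-2,6-dione
Conditions: Ag2CO3 on Celite, toluene, 80 °C
Reagents that add atoms: none
Why: Fétizon oxidation converts the lactol into the δ-lactone under neutral heterogeneous conditions that should spare the alkenes, the ketone α-centre and the hydrogen-bonded phenol.

Step 12
Reactants: 25 lactone from step 11; 26 prenyl acetate
Product: 28 (3S)-3-{(2R,3S,8S)-5-hydroxy-2,3-dimethyl-8-[(S)-lavandulyl]-8-(3-methylbut-2-en-1-yl)-4,7-dioxo-3,4,7,8-tetrahydro-2H-chromen-6-yl}-3-phenylpropanoic acid (CNP0150579.2), via dipotassium phenoxide carboxylate 27 (not isolated)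
Conditions: KOSiMe3 (2.1 equiv), THF, 0 → 23 °C; then 26, Pd2(dba)3·CHCl3 (2.5 mol %), trans-DACH-phenyl bis(phosphinobenzamide) ligand (7.5 mol %, antipode giving 8S), THF, 0 → 23 °C; 1 M HCl work-up
Reagents that add atoms: potassium trimethylsilanolate, C[Si](C)(C)[O-].[K+]
Why: Silanolate cleavage of the lactone frees O7 as a phenoxide, whose less hindered ortho carbon C8 is then prenylated at the unsubstituted allyl terminus in a Tsuji–Trost asymmetric allylic alkylation with dearomatisation (O-alkylation is reversible under palladium), the C8 configuration being fixed by the chiral pocket of the ligand because the existing stereocentres are too remote to bias the face.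

Compound list

1 | (S)-4-benzyl-3-propionyloxazolidin-2-one | CCC(=O)N1[C@@H](Cc2ccccc2)COC1=O | starting material
2 | acetaldehyde | CC=O | starting material
3 | (4S)-4-benzyl-3-[(1Z)-1-(dibutylboranyloxy)prop-1-en-1-yl]oxazolidin-2-one (Z-boron enolate, formed in the flask) | C/C=C(\OB(CCCC)CCCC)N1[C@@H](Cc2ccccc2)COC1=O | intermediate
4 | (4S)-4-benzyl-3-[(2S,3R)-3-hydroxy-2-methylbutanoyl]oxazolidin-2-one | O[C@H](C)[C@H](C)C(=O)N1[C@@H](Cc2ccccc2)COC1=O | intermediate
5 | lithium (2S,3R)-3-hydroxy-2-methylbutaneperoxoate (formed in the flask) | O[C@H](C)[C@H](C)C(=O)O[O-].[Li+] | intermediate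
6 | (2S,3R)-3-hydroxy-2-methylbutanoic acid | O[C@H](C)[C@H](C)C(=O)O | intermediate
7 | benzenesulfonic (2S,3R)-3-hydroxy-2-methylbutanoic anhydride (formed in the flask) | O[C@H](C)[C@H](C)C(=O)OS(=O)(=O)c1ccccc1 | intermediate
8 | (3S,4R)-3,4-dimethyloxetan-2-one (cis-β-lactone) | C[C@H]1OC(=O)[C@H]1C | intermediate
9 | (R)-lavandulol, (2R)-5-methyl-2-(prop-1-en-2-yl)hex-4-en-1-ol | C=C(C)[C@@H](CC=C(C)C)CO | starting material
10 | (3R)-3-(iodomethyl)-2,6-dimethylhepta-1,5-diene ((R)-lavandulyl iodide) | C=C(C)[C@@H](CC=C(C)C)CI | intermediate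
11 | 5-fluororesorcinol (5-fluorobenzene-1,3-diol) | Oc1cc(O)cc(F)c1 | starting material
12 | 1-fluoro-3,5-bis(methoxymethoxy)benzene | COCOc1cc(F)cc(OCOC)c1 | intermediate
13 | [4-fluoro-2,6-bis(methoxymethoxy)phenyl]lithium (formed in the flask) | [Li]c1c(OCOC)cc(F)cc1OCOC | intermediate
14 | [4-fluoro-2,6-bis(methoxymethoxy)phenyl]trimethylsilane (formed in the flask) | C[Si](C)(C)c1c(OCOC)cc(F)cc1OCOC | intermediate
15 | [6-fluoro-2,4-bis(methoxymethoxy)-3-(trimethylsilyl)phenyl]lithium (formed in the flask) | [Li]c1c(F)cc(OCOC)c([Si](C)(C)C)c1OCOC | intermediate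
16 | [4-fluoro-3-iodo-2,6-bis(methoxymethoxy)phenyl]trimethylsilane | Ic1c(F)cc(OCOC)c([Si](C)(C)C)c1OCOC | intermediate
17 | [(2R)-5-methyl-2-(prop-1-en-2-yl)hex-4-en-1-yl]zinc iodide (formed in the flask) | C=C(C)[C@@H](CC=C(C)C)C[Zn]I | intermediate
18 | {4-fluoro-2,6-bis(methoxymethoxy)-3-[(2S)-5-methyl-2-(prop-1-en-2-yl)hex-4-en-1-yl]phenyl}trimethylsilane | C=C(C)[C@@H](CC=C(C)C)Cc1c(F)cc(OCOC)c([Si](C)(C)C)c1OCOC | intermediate
19 | {6-fluoro-2,4-bis(methoxymethoxy)-5-[(2S)-5-methyl-2-(prop-1-en-2-yl)hex-4-en-1-yl]-3-(trimethylsilyl)phenyl}lithium (formed in the flask) | C=C(C)[C@@H](CC=C(C)C)Cc1c(F)c([Li])c(OCOC)c([Si](C)(C)C)c1OCOC | intermediate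
20 | lithium (2R,3S)-4-{6-fluoro-2,4-bis(methoxymethoxy)-5-[(2S)-5-methyl-2-(prop-1-en-2-yl)hex-4-en-1-yl]-3-(trimethylsilyl)phenyl}-3-methyl-4-oxobutan-2-olate (formed in the flask) | C=C(C)[C@@H](CC=C(C)C)Cc1c(F)c(C(=O)[C@@H](C)[C@@H](C)O[Li])c(OCOC)c([Si](C)(C)C)c1OCOC | intermediate
21 | (2R,3S)-5,7-bis(methoxymethoxy)-2,3-dimethyl-8-[(2S)-5-methyl-2-(prop-1-en-2-yl)hex-4-en-1-yl]-6-(trimethylsilyl)-2,3-dihydro-4H-chromen-4-one | C=C(C)[C@@H](CC=C(C)C)Cc1c(OCOC)c([Si](C)(C)C)c(OCOC)c2c1O[C@H](C)[C@H](C)C2=O | intermediate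
22 | (2R,3S)-5,7-dihydroxy-2,3-dimethyl-8-[(2S)-5-methyl-2-(prop-1-en-2-yl)hex-4-en-1-yl]-2,3-dihydro-4H-chromen-4-one | C=C(C)[C@@H](CC=C(C)C)Cc1c(O)cc(O)c2c1O[C@H](C)[C@H](C)C2=O | intermediate
23 | (E)-cinnamaldehyde | O=C/C=C/c1ccccc1 | starting material
24 | (4S,7S,8R)-2,5-dihydroxy-7,8-dimethyl-10-[(2S)-5-methyl-2-(prop-1-en-2-yl)hex-4-en-1-yl]-4-phenyl-3,4,7,8-tetrahydro-2H,6H-pyrano[3,2-g]chromen-6-one (lactol, both anomers) | C=C(C)[C@@H](CC=C(C)C)Cc1c2OC(O)C[C@@H](c3ccccc3)c2c(O)c2c1O[C@H](C)[C@H](C)C2=O | intermediate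
25 | (4S,7S,8R)-5-hydroxy-7,8-dimethyl-10-[(2S)-5-methyl-2-(prop-1-en-2-yl)hex-4-en-1-yl]-4-phenyl-3,4,7,8-tetrahydro-2H,6H-pyrano[3,2-g]chromene-2,6-dione | C=C(C)[C@@H](CC=C(C)C)Cc1c2OC(=O)C[C@@H](c3ccccc3)c2c(O)c2c1O[C@H](C)[C@H](C)C2=O | intermediate
26 | prenyl acetate (3-methylbut-2-en-1-yl acetate) | CC(=O)OCC=C(C)C | starting material
27 | dipotassium (3S)-3-{(2R,3S)-5-hydroxy-2,3-dimethyl-8-[(2S)-5-methyl-2-(prop-1-en-2-yl)hex-4-en-1-yl]-7-oxido-4-oxo-3,4-dihydro-2H-chromen-6-yl}-3-phenylpropanoate (formed in the flask) | C=C(C)[C@@H](CC=C(C)C)Cc1c([O-])c([C@@H](CC(=O)[O-])c3ccccc3)c(O)c2c1O[C@H](C)[C@H](C)C2=O.[K+].[K+] | intermediate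
28 | (3S)-3-{(2R,3S,8S)-5-hydroxy-2,3-dimethyl-8-[(2S)-5-methyl-2-(prop-1-en-2-yl)hex-4-en-1-yl]-8-(3-methylbut-2-en-1-yl)-4,7-dioxo-3,4,7,8-tetrahydro-2H-chromen-6-yl}-3-phenylpropanoic acid (CNP0150579.2) | C=C(C)[C@@H](CC=C(C)C)C[C@]1(CC=C(C)C)C(=O)C([C@@H](CC(=O)O)c2ccccc2)=C(O)C2=C1O[C@H](C)[C@H](C)C2=O | target

Total step count: 12. Longest linear sequence: 8 steps (11 → 28 through steps 5–12; equally 1 → 28 through steps 1–3 and 8–12).

Steps most likely to fail

1. Step 8. Three processes can erode the one-flask ring expansion: proton transfer from the α-position of the lactone to the aryllithium, retro-aldol cleavage or α-epimerisation of the lithium aldolate before ring closure, and loss of LiF from the aryllithium on warming. The fallback makes the two bonds separately, setting out from 4 and 18 and returning at 21. Aldol imide 4 would be converted with MeNH(OMe)·HCl and AlMe3 into the Weinreb amide (2S,3R)-3-hydroxy-N-methoxy-N,2-dimethylbutanamide F1, which is silylated (Et3SiCl, imidazole) to its triethylsilyl ether F2. Aryllithium 19, generated from 18 as in step 8, would be acylated by F2 at −78 °C to the ortho-fluoroaryl β-silyloxy ketone F3; the chelated tetrahedral adduct rules out enolisation and over-addition. Fluoride (Bu4NF, THF, 0 °C) would then unmask the alkoxide, which closes ring B by SNAr to give 21.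

2. Step 12. The risks are poor facial selectivity at C8, competing alkylation at oxygen or at C6, and base-induced epimerisation at C3 of the cis-chromanone. The fallback sets out from 25 and returns at 28 without a catalyst: aqueous LiOH in THF at 0 °C opens the lactone, and prenyl bromide is added to the same aqueous phenoxide solution (water suppresses O-alkylation). After acidification this should give 28 together with the C8-epimeric acid F4, and the two diastereomers would be separated by preparative HPLC. Control of the quaternary centre is traded for a separation.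

3. Step 10. The risks are low nucleophilicity of the ketone-deactivated phenol towards the iminium ion, competing oxa-Michael addition and weak stereoinduction. The fallback sets out from 22 and returns at 25, bypassing 24, and sets the benzylic centre by hydride delivery instead. The free 7-hydroxyl of 22 would be esterified with phenylpropiolic acid (DCC, DMAP) to the aryl propiolate F5. Intramolecular hydroarylation at C6 (Ph3PAuCl, AgOTf, CH2Cl2) should give the 4-phenylcoumarin F6. Asymmetric conjugate reduction with copper hydride (Cu(OAc)2·H2O, DTBM-SEGPHOS, (EtO)2MeSiH, t-BuOH, toluene), using the ligand antipode that gives the (4S)-lactone, then leads to 25.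

Further compounds
F1 | step 8 | (2S,3R)-3-hydroxy-N-methoxy-N,2-dimethylbutanamide | O[C@H](C)[C@H](C)C(=O)N(C)OC
F2 | step 8 | (2S,3R)-N-methoxy-N,2-dimethyl-3-(triethylsilyloxy)butanamide | CC[Si](CC)(CC)O[C@H](C)[C@H](C)C(=O)N(C)OC
F3 | step 8 | (2S,3R)-1-{6-fluoro-2,4-bis(methoxymethoxy)-5-[(2S)-5-methyl-2-(prop-1-en-2-yl)hex-4-en-1-yl]-3-(trimethylsilyl)phenyl}-2-methyl-3-(triethylsilyloxy)butan-1-one | C=C(C)[C@@H](CC=C(C)C)Cc1c(F)c(C(=O)[C@@H](C)[C@@H](C)O[Si](CC)(CC)CC)c(OCOC)c([Si](C)(C)C)c1OCOC
F4 | step 12 | (3S)-3-{(2R,3S,8R)-5-hydroxy-2,3-dimethyl-8-[(2S)-5-methyl-2-(prop-1-en-2-yl)hex-4-en-1-yl]-8-(3-methylbut-2-en-1-yl)-4,7-dioxo-3,4,7,8-tetrahydro-2H-chromen-6-yl}-3-phenylpropanoic acid (C8 epimer of 28) | C=C(C)[C@@H](CC=C(C)C)C[C@@]1(CC=C(C)C)C(=O)C([C@@H](CC(=O)O)c2ccccc2)=C(O)C2=C1O[C@H](C)[C@H](C)C2=O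
F5 | step 10 | (2R,3S)-5-hydroxy-2,3-dimethyl-8-[(2S)-5-methyl-2-(prop-1-en-2-yl)hex-4-en-1-yl]-4-oxo-3,4-dihydro-2H-chromen-7-yl 3-phenylprop-2-ynoate | C=C(C)[C@@H](CC=C(C)C)Cc1c(OC(=O)C#Cc3ccccc3)cc(O)c2c1O[C@H](C)[C@H](C)C2=O
F6 | step 10 | (7S,8R)-5-hydroxy-7,8-dimethyl-10-[(2S)-5-methyl-2-(prop-1-en-2-yl)hex-4-en-1-yl]-4-phenyl-7,8-dihydro-2H,6H-pyrano[3,2-g]chromene-2,6-dione | C=C(C)[C@@H](CC=C(C)C)Cc1c2OC(=O)C=C(c3ccccc3)c2c(O)c2c1O[C@H](C)[C@H](C)C2=O
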